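**Retrosynthetic overview**
1. Target 29 (6,7-cis-fused lactone; 6S,7R,8R,10R, acyl 2R) ⇐ unmasking of the C13 dimethylamine adduct 27, which protects the α-methylene lactone during ring closure.
2. Ten-membered carbocycle (formed second) ⇐ proposed macrocyclising carbonylative Heck reaction of 26: C4–I + CO (becomes C3) + the C1=C2 vinyl group; makes C3–C4, C2–C3 and the E-enone.
3. γ-Lactone (formed first) ⇐ chromium-mediated 2-(methoxycarbonyl)allylation/lactonisation of (Z)-3-iodobut-2-enal 17 with (Z)-bromoenoate 13; sets C6 and C7 from C8.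
4. 13 ⇐ Morita–Baylis–Hillman reaction/bromination of α-PMB-oxy aldehyde 10; C8 from proline α-aminoxylation, C10 from (R)-linalool 1, acyl group from (R)-2-methylbutanoic acid 22.

Assumption: atoms carry germacranolide numbers (C1–C10 carbocycle, C11–C13 lactone carbons, C14/C15 methyls); commercial (R)-(−)-linalool and (R)-2-methylbutanoic acid are taken as enantiopure.

**Route**

Step 1
Reactants: 1 (R)-(−)-linalool
Product: 2 (3R)-3,7-dimethyl-3-(triethylsilyloxy)octa-1,6-diene
Conditions: Et3SiOTf, 2,6-lutidine, CH2Cl2, −78 to 0 °C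
Reagents that add atoms: triethylsilyl trifluoromethanesulfonate, CC[Si](CC)(CC)OS(=O)(=O)C(F)(F)F
Why: Silyl triflate O-silylation of the hindered tertiary alcohol blocks lactol formation with the later C7 aldehyde and leaves the chiral-pool C10 centre untouched.

Step 2
Reactants: 2 (3R)-3,7-dimethyl-3-(triethylsilyloxy)octa-1,6-diene
Product: 4 (4R)-4-methyl-4-(triethylsilyloxy)hex-5-enal, via secondary ozonide 3 (not isolated)
Conditions: O3 (1 equiv, Sudan red 7B end point), CH2Cl2, −78 °C; then Me2S, −78 °C to rt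
Reagents that add atoms: ozone, [O-][O+]=O
Why: Criegee ozonolysis is chemoselective for the electron-rich trisubstituted alkene over the hindered vinyl group when ozone is titrated, and reductive work-up of the ozonide gives the C7 aldehyde.

Step 3
Reactants: 4 (4R)-4-methyl-4-(triethylsilyloxy)hex-5-enal
Product: 6 (2R,4R)-2-(anilinooxy)-4-methyl-4-(triethylsilyloxy)hex-5-en-1-ol, via alpha-aminoxy aldehyde 5 (not isolated)
Conditions: PhNO (slow addition), L-proline (30 mol %), MeCN, −20 °C; then NaBH4, EtOH, 0 °C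
Reagents that add atoms: nitrosobenzene, O=Nc1ccccc1
Why: Proline enamine catalysis (α-aminoxylation, O-selective nitroso aldol through the hydrogen-bonded List–Houk transition state) sets C8 as R under catalyst control, and in situ reduction prevents racemisation of the labile α-aminoxy aldehyde.

Step 4
Reactants: 6 (2R,4R)-2-(anilinooxy)-4-methyl-4-(triethylsilyloxy)hex-5-en-1-ol
Product: 7 (2R,4R)-4-methyl-4-(triethylsilyloxy)hex-5-ene-1,2-diol
Conditions: Zn, AcOH, EtOH, rt
Reagents that add atoms: none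
Why: Reductive N–O cleavage releases the 1,2-diol without touching the alkene or either stereocentre.

Step 5
Reactants: 7 (2R,4R)-4-methyl-4-(triethylsilyloxy)hex-5-ene-1,2-diol
Product: 8 (4R)-2-(4-methoxyphenyl)-4-[(2R)-2-methyl-2-(triethylsilyloxy)but-3-en-1-yl]-1,3-dioxolane (both acetal epimers)
Conditions: 4-MeOC6H4CH(OMe)2, PPTS (cat.), CH2Cl2, rt
Reagents that add atoms: 4-methoxybenzaldehyde dimethyl acetal, COC(OC)c1ccc(OC)cc1
Why: Acid-catalysed transacetalisation gives the five-membered p-methoxybenzylidene acetal; the acetal carbon is an inconsequential mixture.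

Step 6
Reactants: 8 the p-methoxybenzylidene acetal
Product: 9 (2R,4R)-2-[(4-methoxybenzyl)oxy]-4-methyl-4-(triethylsilyloxy)hex-5-en-1-ol
Conditions: i-Bu2AlH, CH2Cl2, −78 to 0 °C
Reagents that add atoms: none
Why: Regioselective reductive acetal opening: aluminium coordinates the less hindered primary oxygen, so the PMB ether stays on the secondary C8 oxygen and the primary alcohol is freed.

Step 7
Reactants: 9 (2R,4R)-2-[(4-methoxybenzyl)oxy]-4-methyl-4-(triethylsilyloxy)hex-5-en-1-ol
Product: 10 (2R,4R)-2-[(4-methoxybenzyl)oxy]-4-methyl-4-(triethylsilyloxy)hex-5-enal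
Conditions: Dess–Martin periodinane, CH2Cl2, 0 °C to rt
Reagents that add atoms: none
Why: Dess–Martin oxidation gives the α-alkoxy aldehyde under near-neutral conditions without epimerising C8.

Step 8
Reactants: 10 the α-PMB-oxy aldehyde; 11 methyl acrylate
Product: 12 methyl (4R,6R)-3-hydroxy-4-[(4-methoxybenzyl)oxy]-6-methyl-2-methylidene-6-(triethylsilyloxy)oct-7-enoate (C3 epimers)
Conditions: methyl acrylate (neat, excess), DABCO (1 equiv), MeOH (cat.), rt, 4 d
Reagents that add atoms: none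
Why: Morita–Baylis–Hillman reaction; the electron-poor α-alkoxy aldehyde is a good acceptor for the DABCO–acrylate enolate, and the new carbinol centre is destroyed in the next step.

Step 9
Reactants: 12 the Morita–Baylis–Hillman adduct
Product: 13 methyl (2Z,4R,6R)-2-(bromomethyl)-4-[(4-methoxybenzyl)oxy]-6-methyl-6-(triethylsilyloxy)octa-2,7-dienoate
Conditions: NBS, Me2S, CH2Cl2, 0 °C to rt
Reagents that add atoms: N-bromosuccinimide, BrN1C(=O)CCC1=O
Why: Corey–Kim-type activation of the allylic alcohol and SN2' bromide delivery give the rearranged primary bromide as the preferred Z isomer (C8 cis to CH2Br).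

Step 10
Reactants: 14 ethyl but-2-ynoate
Product: 15 ethyl (2Z)-3-iodobut-2-enoate
Conditions: NaI, AcOH, 115 °C
Reagents that add atoms: sodium iodide, [Na+].[I-]
Why: Conjugate anti-hydroiodination of the ynoate by HI made in situ gives the (Z)-β-iodo enoate with iodine cis to the ester.

Step 11
Reactants: 15 ethyl (2Z)-3-iodobut-2-enoate
Product: 16 (2Z)-3-iodobut-2-en-1-ol
Conditions: i-Bu2AlH, CH2Cl2, −78 °C
Reagents that add atoms: none
Why: Ester reduction to the allylic alcohol leaves the alkenyl iodide and the alkene geometry intact at low temperature.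

Step 12
Reactants: 16 (2Z)-3-iodobut-2-en-1-ol
Product: 17 (2Z)-3-iodobut-2-enal
Conditions: MnO2, CH2Cl2, rt, dark; used crude
Reagents that add atoms: none
Why: Allylic alcohol oxidation on MnO2 is neutral and keeps the Z geometry.

Step 13
Reactants: 13 the (Z)-bromoenoate; 17 (2Z)-3-iodobut-2-enal
Product: 20 (4R,5R)-5-[(1Z)-2-iodoprop-1-en-1-yl]-4-{(1R,3R)-1-[(4-methoxybenzyl)oxy]-3-methyl-3-(triethylsilyloxy)pent-4-en-1-yl}-3-methylideneoxolan-2-one (cis-lactone), via allylchromium dichloride 18 (not isolated), via hydroxy ester 19 (not isolated)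
Conditions: CrCl2 (nickel-free, 4 equiv), THF, 0 °C to rt; then PPTS, CH2Cl2, rt
Reagents that add atoms: chromium dichloride, Cl[Cr]Cl
Why: Nozaki–Hiyama-type chromium Barbier 2-(alkoxycarbonyl)allylation in which the Z allylchromium reacts through a closed chair transition state to give the syn adduct (C6 and C7, cis-lactone) and the aldehyde adds anti to the C9 chain with H8 in the alkene plane (allylic 1,3-strain), so C7 is set correctly relative to C8; nickel-free CrCl2 spares the alkenyl iodide and acid closes the lactone.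

Step 14
Reactants: 20 the PMB-protected cis-lactone
Product: 21 (4R,5R)-4-[(1R,3R)-1-hydroxy-3-methyl-3-(triethylsilyloxy)pent-4-en-1-yl]-5-[(1Z)-2-iodoprop-1-en-1-yl]-3-methylideneoxolan-2-one
Conditions: DDQ, CH2Cl2/pH 7 buffer, 0 °C
Reagents that add atoms: none
Why: Oxidative PMB ether cleavage by DDQ through the benzylic oxocarbenium ion; silyl ether, alkenyl iodide and enoate are inert.

Step 15
Reactants: 21 the C8 alcohol; 22 (2R)-2-methylbutanoic acid
Product: 24 (1R,3R)-1-{(2R,3R)-2-[(1Z)-2-iodoprop-1-en-1-yl]-4-methylidene-5-oxooxolan-3-yl}-3-methyl-3-(triethylsilyloxy)pent-4-en-1-yl (2R)-2-methylbutanoate, via O-acylisourea 23 (not isolated)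
Conditions: DIC, DMAP (cat.), CH2Cl2, 0 °C to rt
Reagents that add atoms: N,N'-diisopropylcarbodiimide, CC(C)N=C=NC(C)C
Why: Steglich esterification acylates the secondary C8 hydroxyl, and low temperature with catalytic DMAP keeps the α-stereocentre of the acid intact.

Step 16
Reactants: 24 the C8 ester
Product: 25 (1R,3R)-3-hydroxy-1-{(2R,3R)-2-[(1Z)-2-iodoprop-1-en-1-yl]-4-methylidene-5-oxooxolan-3-yl}-3-methylpent-4-en-1-yl (2R)-2-methylbutanoate
Conditions: HF·pyridine, THF, 0 °C to rt
Reagents that add atoms: none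
Why: Fluoride-mediated desilylation frees the tertiary C10 hydroxyl, which makes the vinyl group a better insertion partner in the ring closure.

Step 17
Reactants: 25 the tertiary alcohol
Product: 26 (1R,3R)-1-{(2R,3R)-4-[(dimethylamino)methyl]-2-[(1Z)-2-iodoprop-1-en-1-yl]-5-oxooxolan-3-yl}-3-hydroxy-3-methylpent-4-en-1-yl (2R)-2-methylbutanoate (epimers at the aminomethyl-bearing carbon)
Conditions: Me2NH (2 M in THF), MeOH, rt
Reagents that add atoms: dimethylamine, CNC
Why: Aza-Michael addition masks the α-methylene lactone, the alkene most prone to 6-exo capture by an acylpalladium species, as its Mannich base.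

Step 18
Reactants: 26 the masked iodo-diene
Product: 27 [(3aR,4R,6R,7E,10Z,11aS)-3-[(dimethylamino)methyl]-6-hydroxy-6,10-dimethyl-2,9-dioxo-2,3,3a,4,5,6,9,11a-octahydrocyclodeca[b]furan-4-yl] (2R)-2-methylbutanoate (C3 epimers)
Conditions: Pd(OAc)2 (10 mol %), 1,3-bis(diphenylphosphino)propane (12 mol %), Ag2CO3 (1.2 equiv), CO (1 atm), 1,4-dioxane (2 mM, slow addition), 60 °C
Reagents that add atoms: carbon monoxide, [C-]#[O+]
Why: Proposed new method: a macrocyclising carbonylative Heck reaction (intramolecular acylpalladation) in which zerovalent palladium adds oxidatively to the C4–I bond with retention of Z geometry, CO inserts to give the unsaturated acyl complex of divalent palladium (C3), silver abstracts iodide so the cationic diphosphine complex binds the hydroxyl-bearing terminal vinyl group, 1,2-insertion places the acyl group on terminal C2 and palladium on C1, and syn β-hydride elimination of a C2 hydrogen (C10 has none) gives the E-enone, so C3–C4, C2–C3 and the ten-membered ring form in one step; the closest known chemistry is the intermolecular carbonylative Heck reaction of aryl or alkenyl halides with alkenes, cyclic acylpalladation to five- and six-membered rings, and carbonylative Stille macrocyclisation to dienones.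

Step 19
Reactants: 27 the masked macrocycle
Product: 29 [(3aR,4R,6R,7E,10Z,11aS)-6-hydroxy-6,10-dimethyl-3-methylidene-2,9-dioxo-3a,4,5,11a-tetrahydrocyclodeca[b]furan-4-yl] (2R)-2-methylbutanoate (target), via ammonium iodide 28 (not isolated)
Conditions: MeI, THF, rt; then aq. NaHCO3, CH2Cl2, rt
Reagents that add atoms: iodomethane, CI
Why: N-methylation followed by E1cB (Hofmann-type) loss of trimethylamine regenerates the α-methylene lactone under mild base that leaves the dienone and both esters alone.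

**Compound list**
1 | (R)-(−)-linalool, (3R)-3,7-dimethylocta-1,6-dien-3-ol | CC(C)=CCC[C@@](C)(O)C=C | starting material
2 | (3R)-3,7-dimethyl-3-(triethylsilyloxy)octa-1,6-diene | CC(C)=CCC[C@@](C)(O[Si](CC)(CC)CC)C=C | intermediate
3 | secondary ozonide, 3,3-dimethyl-5-[(3R)-3-methyl-3-(triethylsilyloxy)pent-4-en-1-yl]-1,2,4-trioxolane (not isolated) | CC1(C)OOC(CC[C@@](C)(O[Si](CC)(CC)CC)C=C)O1 | intermediate
4 | (4R)-4-methyl-4-(triethylsilyloxy)hex-5-enal | O=CCC[C@@](C)(O[Si](CC)(CC)CC)C=C | intermediate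
5 | (2R,4R)-2-(anilinooxy)-4-methyl-4-(triethylsilyloxy)hex-5-enal (not isolated) | O=C[C@H](ONc1ccccc1)C[C@@](C)(O[Si](CC)(CC)CC)C=C | intermediate
6 | (2R,4R)-2-(anilinooxy)-4-methyl-4-(triethylsilyloxy)hex-5-en-1-ol | OC[C@H](ONc1ccccc1)C[C@@](C)(O[Si](CC)(CC)CC)C=C | intermediate
7 | (2R,4R)-4-methyl-4-(triethylsilyloxy)hex-5-ene-1,2-diol | OC[C@H](O)C[C@@](C)(O[Si](CC)(CC)CC)C=C | intermediate
8 | (4R)-2-(4-methoxyphenyl)-4-[(2R)-2-methyl-2-(triethylsilyloxy)but-3-en-1-yl]-1,3-dioxolane (acetal epimers) | COc1ccc(cc1)C1OC[C@H](O1)C[C@@](C)(O[Si](CC)(CC)CC)C=C | intermediate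
9 | (2R,4R)-2-[(4-methoxybenzyl)oxy]-4-methyl-4-(triethylsilyloxy)hex-5-en-1-ol | OC[C@H](OCc1ccc(OC)cc1)C[C@@](C)(O[Si](CC)(CC)CC)C=C | intermediate
10 | (2R,4R)-2-[(4-methoxybenzyl)oxy]-4-methyl-4-(triethylsilyloxy)hex-5-enal | O=C[C@H](OCc1ccc(OC)cc1)C[C@@](C)(O[Si](CC)(CC)CC)C=C | intermediate
11 | methyl acrylate | C=CC(=O)OC | starting material
12 | methyl (4R,6R)-3-hydroxy-4-[(4-methoxybenzyl)oxy]-6-methyl-2-methylidene-6-(triethylsilyloxy)oct-7-enoate (C3 epimers) | C=C(C(=O)OC)C(O)[C@H](OCc1ccc(OC)cc1)C[C@@](C)(O[Si](CC)(CC)CC)C=C | intermediate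
13 | methyl (2Z,4R,6R)-2-(bromomethyl)-4-[(4-methoxybenzyl)oxy]-6-methyl-6-(triethylsilyloxy)octa-2,7-dienoate | COC(=O)/C(CBr)=C/[C@H](OCc1ccc(OC)cc1)C[C@@](C)(O[Si](CC)(CC)CC)C=C | intermediate
14 | ethyl but-2-ynoate | CC#CC(=O)OCC | starting material
15 | ethyl (2Z)-3-iodobut-2-enoate | C/C(I)=C/C(=O)OCC | intermediate
16 | (2Z)-3-iodobut-2-en-1-ol | C/C(I)=C/CO | intermediate
17 | (2Z)-3-iodobut-2-enal | C/C(I)=C/C=O | intermediate
18 | dichloro[(2Z,4R,6R)-2-(methoxycarbonyl)-4-[(4-methoxybenzyl)oxy]-6-methyl-6-(triethylsilyloxy)octa-2,7-dien-1-yl]chromium (trivalent chromium, not isolated) | Cl[Cr](Cl)C/C(C(=O)OC)=C\[C@H](OCc1ccc(OC)cc1)C[C@@](C)(O[Si](CC)(CC)CC)C=C | intermediate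
19 | methyl (3S,4R,5Z)-4-hydroxy-6-iodo-3-{(1R,3R)-1-[(4-methoxybenzyl)oxy]-3-methyl-3-(triethylsilyloxy)pent-4-en-1-yl}-2-methylidenehept-5-enoate (not isolated) | COC(=O)C(=C)[C@@H]([C@@H](O)/C=C(/C)I)[C@H](OCc1ccc(OC)cc1)C[C@@](C)(O[Si](CC)(CC)CC)C=C | intermediate
20 | (4R,5R)-5-[(1Z)-2-iodoprop-1-en-1-yl]-4-{(1R,3R)-1-[(4-methoxybenzyl)oxy]-3-methyl-3-(triethylsilyloxy)pent-4-en-1-yl}-3-methylideneoxolan-2-one | C=C1C(=O)O[C@@H](/C=C(/C)I)[C@H]1[C@H](OCc2ccc(OC)cc2)C[C@@](C)(O[Si](CC)(CC)CC)C=C | intermediate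
21 | (4R,5R)-4-[(1R,3R)-1-hydroxy-3-methyl-3-(triethylsilyloxy)pent-4-en-1-yl]-5-[(1Z)-2-iodoprop-1-en-1-yl]-3-methylideneoxolan-2-one | C=C1C(=O)O[C@@H](/C=C(/C)I)[C@H]1[C@H](O)C[C@@](C)(O[Si](CC)(CC)CC)C=C | intermediate
22 | (2R)-2-methylbutanoic acid | CC[C@@H](C)C(=O)O | starting material
23 | O-[(2R)-2-methylbutanoyl]-N,N'-diisopropylisourea (not isolated) | CC[C@@H](C)C(=O)OC(=NC(C)C)NC(C)C | intermediate
24 | (1R,3R)-1-{(2R,3R)-2-[(1Z)-2-iodoprop-1-en-1-yl]-4-methylidene-5-oxooxolan-3-yl}-3-methyl-3-(triethylsilyloxy)pent-4-en-1-yl (2R)-2-methylbutanoate | C=C1C(=O)O[C@@H](/C=C(/C)I)[C@H]1[C@H](OC(=O)[C@H](C)CC)C[C@@](C)(O[Si](CC)(CC)CC)C=C | intermediate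
25 | (1R,3R)-3-hydroxy-1-{(2R,3R)-2-[(1Z)-2-iodoprop-1-en-1-yl]-4-methylidene-5-oxooxolan-3-yl}-3-methylpent-4-en-1-yl (2R)-2-methylbutanoate | C=C1C(=O)O[C@@H](/C=C(/C)I)[C@H]1[C@H](OC(=O)[C@H](C)CC)C[C@@](C)(O)C=C | intermediate
26 | (1R,3R)-1-{(2R,3R)-4-[(dimethylamino)methyl]-2-[(1Z)-2-iodoprop-1-en-1-yl]-5-oxooxolan-3-yl}-3-hydroxy-3-methylpent-4-en-1-yl (2R)-2-methylbutanoate (epimers at oxolane C4) | CN(C)CC1C(=O)O[C@@H](/C=C(/C)I)[C@H]1[C@H](OC(=O)[C@H](C)CC)C[C@@](C)(O)C=C | intermediate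
27 | [(3aR,4R,6R,7E,10Z,11aS)-3-[(dimethylamino)methyl]-6-hydroxy-6,10-dimethyl-2,9-dioxo-2,3,3a,4,5,6,9,11a-octahydrocyclodeca[b]furan-4-yl] (2R)-2-methylbutanoate (C3 epimers) | CN(C)CC1C(=O)O[C@H]2/C=C(/C)C(=O)/C=C/[C@](C)(O)C[C@@H](OC(=O)[C@H](C)CC)[C@@H]12 | intermediate
28 | N-methyl ammonium iodide of 27 (trimethylammoniomethyl lactone, not isolated) | C[N+](C)(C)CC1C(=O)O[C@H]2/C=C(/C)C(=O)/C=C/[C@](C)(O)C[C@@H](OC(=O)[C@H](C)CC)[C@@H]12.[I-] | intermediate
29 | [(3aR,4R,6R,7E,10Z,11aS)-6-hydroxy-6,10-dimethyl-3-methylidene-2,9-dioxo-3a,4,5,11a-tetrahydrocyclodeca[b]furan-4-yl] (2R)-2-methylbutanoate | C=C1C(=O)O[C@H]2/C=C(/C)C(=O)/C=C/[C@](C)(O)C[C@@H](OC(=O)[C@H](C)CC)[C@@H]12 | target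

**Totals and risks**

Total step count: 19. Longest linear sequence: 16 steps (steps 1–9 and 13–19 from linalool); steps 10–12 make the three-step side branch to 17.

The three steps most likely to fail:

Step 18 (the proposed new ring closure). Risks are oligomerisation, direct non-carbonylative Heck coupling, ionisation of the allylic lactone C6–O bond by zerovalent palladium, and formation of the Z-enone, which would be trapped as the C3 hemiketal with the C10 hydroxyl. Fallback with known chemistry: it sets out from 26 and comes back at 27. Cross-metathesis of the terminal vinyl group of 26 (as its TsOH salt) with crotonaldehyde (second-generation Hoveyda–Grubbs catalyst, CH2Cl2, 40 °C) gives the (E)-enal F1. The masked lactone has no alkene that could compete in ring-closing metathesis. Nozaki–Hiyama–Kishi macrocyclisation (CrCl2, NiCl2 1 mol %, DMSO–THF, 2 mM, rt) joins C4 to the aldehyde carbon and gives the macrocyclic allylic alcohol F2 as C3 epimers. MnO2 oxidation of this bis-allylic alcohol then gives 27.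

Step 13 (chromium allylation/lactonisation). Risks are wrong facial selectivity relative to C8, partial E/Z equilibration of the allylchromium leading to trans-lactone, and 1,4-elimination of the C8 oxygen. Fallback: it sets out from 13 (with 17) and comes back at 20. Pd2(dba)3-catalysed borylation of 13 with B2pin2 (toluene, 50 °C) gives the allylboronate F3. Sc(OTf)3-catalysed allylboration of 17 at −78 °C proceeds through a closed six-membered transition state that is stereospecific for the Z reagent (syn adduct) and involves no reducing metal. PPTS then closes hydroxy ester 19 to 20.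

Step 8 (Morita–Baylis–Hillman reaction). Risks are a slow reaction with the branched α-alkoxy aldehyde and base-induced epimerisation at C8 over several days. Fallback: it sets out from 10 and comes back at 12. Aldol addition of the lithium enolate of methyl 3-(dimethylamino)propanoate (LiN(i-Pr)2, THF, −78 °C) to 10 gives the amino aldol adduct F4. N-oxidation with mCPBA (CH2Cl2, 0 °C) and Cope elimination on warming to rt give 12 without prolonged exposure of the aldehyde to amine base.

**Further compounds**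
F1 | step 18 | (1R,3R,4E)-1-{(2R,3R)-4-[(dimethylamino)methyl]-2-[(1Z)-2-iodoprop-1-en-1-yl]-5-oxooxolan-3-yl}-3-hydroxy-3-methyl-6-oxohex-4-en-1-yl (2R)-2-methylbutanoate | CN(C)CC1C(=O)O[C@@H](/C=C(/C)I)[C@H]1[C@H](OC(=O)[C@H](C)CC)C[C@@](C)(O)/C=C/C=O
F2 | step 18 | 9-hydroxy analogue of 27 (macrocyclic C3 carbinol in germacranolide numbering, both epimers) | CN(C)CC1C(=O)O[C@H]2/C=C(/C)C(O)/C=C/[C@](C)(O)C[C@@H](OC(=O)[C@H](C)CC)[C@@H]12
F3 | step 13 | methyl (2E,4R,6R)-4-[(4-methoxybenzyl)oxy]-6-methyl-2-[(4,4,5,5-tetramethyl-1,3,2-dioxaborolan-2-yl)methyl]-6-(triethylsilyloxy)octa-2,7-dienoate | COC(=O)/C(CB1OC(C)(C)C(C)(C)O1)=C/[C@H](OCc1ccc(OC)cc1)C[C@@](C)(O[Si](CC)(CC)CC)C=C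
F4 | step 8 | methyl (4R,6R)-2-[(dimethylamino)methyl]-3-hydroxy-4-[(4-methoxybenzyl)oxy]-6-methyl-6-(triethylsilyloxy)oct-7-enoate (C2/C3 epimers) | COC(=O)C(CN(C)C)C(O)[C@H](OCc1ccc(OC)cc1)C[C@@](C)(O[Si](CC)(CC)CC)C=C
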